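## Retrosynthetic overview

1. Target ⇒ the pyran ring is closed last, by dehydrogenation of the ortho-prenyl phenol to an ortho-quinone methide and oxa-6π ring closure inside the complete, unprotected methylene-bridged dimer (the presumed biosynthetic order: bridge first, chromene last).
2. Prenylated dimer ⇒ methylene-bridge disconnection into butyrylfilicinic acid, a one-carbon iminium salt and 3-prenylphlorobutyrophenone; bridge formation and ring closure are run in one flask.
3. Both halves ⇒ one common precursor, 2',4',6'-trihydroxybutyrophenone, by dearomative gem-dimethylation (filicinic half) or mono-C-prenylation (aromatic half).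
4. Common precursor ⇒ phloroglucinol + butanoyl chloride (Friedel–Crafts).
5. Ring order: both carbocycles are bought as phloroglucinol (one is dearomatised, neither is built); the only ring constructed is the 2H-pyran, in the final flask.

Assumption: the target has no stereocentre and no stereogenic double bond (the ring alkene is fixed cis by the pyran), so the achiral compound is the target and there is no enantiomer to select; tautomers are drawn as in the given SMILES.

## Route

Step 1
Reactants: 1 phloroglucinol (benzene-1,3,5-triol); 2 butanoyl chloride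
Product: 3 1-(2,4,6-trihydroxyphenyl)butan-1-one (phlorobutyrophenone)
Conditions: AlCl3 (3.5 equiv), PhNO2/CH2Cl2, 0 °C to 45 °C; ice/aq. HCl work-up
Reagents that add atoms: butanoyl chloride, CCCC(Cl)=O
Why: Friedel–Crafts C-acylation of the very electron-rich, threefold-symmetric arene stops at the mono-ketone because one equivalent of acid chloride is used and the AlCl3-chelated aryl ketone is deactivated towards a second acylation.

Step 2
Reactants: 3 1-(2,4,6-trihydroxyphenyl)butan-1-one; 4 iodomethane
Product: 6 butyrylfilicinic acid [2-butanoyl-3,5-dihydroxy-6,6-dimethylcyclohexa-2,4-dien-1-one], via mono-C-methyl ketone 5 (not isolated)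
Conditions: NaOMe (3.2 equiv), MeI (2.3 equiv), MeOH, 0 °C to rt; aq. HCl work-up
Reagents that add atoms: iodomethane, CI
Why: Dearomative double C-alkylation of the phloroglucinol polyanion: the carbon methylated first (in 5) is the most nucleophilic site for the second methylation, and the resulting gem-dimethyl β-triketone cannot re-aromatise and is largely withdrawn from further alkylation as its stabilised, weakly nucleophilic anion; no stereocentre is formed.

Step 3
Reactants: 3 1-(2,4,6-trihydroxyphenyl)butan-1-one; 7 1-bromo-3-methylbut-2-ene (prenyl bromide)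
Product: 8 1-[2,4,6-trihydroxy-3-(3-methylbut-2-en-1-yl)phenyl]butan-1-one
Conditions: prenyl bromide (1.0 equiv), 10% aq. KOH, 0 °C, 2 h; then aq. HCl
Reagents that add atoms: 1-bromo-3-methylbut-2-ene, CC(C)=CCBr
Why: Phenolate C-alkylation in water, where hydrogen bonding to the phenolate oxygens suppresses O-alkylation; the two free ring carbons of 3 are equivalent, so only mono- versus poly-alkylation has to be held by stoichiometry and low temperature.

Step 4
Reactants: 6 butyrylfilicinic acid; 8 1-[2,4,6-trihydroxy-3-(3-methylbut-2-en-1-yl)phenyl]butan-1-one; 9 N,N-dimethylmethyleneiminium chloride, [CH2=NMe2]Cl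
Product: 14 target, via Mannich base hydrochloride 10 (not isolated), via methylene trione 11 (not isolated), via prenylated dimer 12 (not isolated), via ortho-quinone methide 13 (not isolated)
Conditions: 6 + [CH2=NMe2]Cl (1.05 equiv each), MeCN, 0 °C to rt, 1 h; then 8 (1.0 equiv), 60 °C, 3 h; then DDQ (2,3-dichloro-5,6-dicyano-1,4-benzoquinone, 1.1 equiv), 0 °C to rt, 1 h, same flask; aq. HCl work-up
Reagents that add atoms: N,N-dimethylmethyleneiminium chloride, C=[N+](C)C.[Cl-]
Why: Proposed new method: a one-flask merger of three known reaction types not yet run on this substrate — Mannich aminomethylation of the only enolic CH of 6 gives 10, which on warming loses dimethylamine hydrochloride (retro-Michael) to the methylene trione 11 that alkylates the single free ring carbon of 8 (Michael/Friedel–Crafts-type addition, the laboratory counterpart of the presumed biosynthetic methylene bridging) to give 12; DDQ then abstracts hydride from the benzylic-allylic CH2 of the prenyl group (the bridge CH2, flanked by four ortho oxygens and twisted out of both ring planes, is expected to react more slowly, and the amine stays protonated and inert), and the ortho-quinone methide 13 closes by oxa-6π electrocyclisation through the oxygen next to the butanoyl group, because the bridge-flanked para oxygen is held in the inter-ring hydrogen bond and buttressed by the filicinylmethyl group; the closest known reaction type is the DDQ cyclodehydrogenation of ortho-prenylphenols to 2,2-dimethyl-2H-chromenes, and no stereocentre is formed.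

## Compound list

1 | phloroglucinol (benzene-1,3,5-triol) | Oc1cc(O)cc(O)c1 | starting material
2 | butanoyl chloride | CCCC(Cl)=O | starting material
3 | 1-(2,4,6-trihydroxyphenyl)butan-1-one (phlorobutyrophenone) | CCCC(=O)c1c(O)cc(O)cc1O | intermediate
4 | iodomethane | CI | starting material
5 | 1-(2,4,6-trihydroxy-3-methylphenyl)butan-1-one (mono-C-methyl ketone, not isolated) | CCCC(=O)c1c(O)cc(O)c(C)c1O | intermediate
6 | 2-butanoyl-3,5-dihydroxy-6,6-dimethylcyclohexa-2,4-dien-1-one (butyrylfilicinic acid) | CCCC(=O)C1=C(O)C=C(O)C(C)(C)C1=O | intermediate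
7 | 1-bromo-3-methylbut-2-ene (prenyl bromide) | CC(C)=CCBr | starting material
8 | 1-[2,4,6-trihydroxy-3-(3-methylbut-2-en-1-yl)phenyl]butan-1-one | CCCC(=O)c1c(O)cc(O)c(CC=C(C)C)c1O | intermediate
9 | N,N-dimethylmethyleneiminium chloride | C=[N+](C)C.[Cl-] | starting material
10 | 2-butanoyl-4-[(dimethylamino)methyl]-3,5-dihydroxy-6,6-dimethylcyclohexa-2,4-dien-1-one hydrochloride (Mannich base hydrochloride, not isolated) | CCCC(=O)C1=C(O)C(C[NH+](C)C)=C(O)C(C)(C)C1=O.[Cl-] | intermediate
11 | 2-butanoyl-3-hydroxy-6,6-dimethyl-4-methylidenecyclohex-2-ene-1,5-dione (methylene trione, not isolated) | CCCC(=O)C1=C(O)C(=C)C(=O)C(C)(C)C1=O | intermediate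
12 | 2-butanoyl-4-{[3-butanoyl-2,4,6-trihydroxy-5-(3-methylbut-2-en-1-yl)phenyl]methyl}-3,5-dihydroxy-6,6-dimethylcyclohexa-2,4-dien-1-one (prenylated dimer, not isolated) | CCCC(=O)C1=C(O)C(Cc2c(O)c(CC=C(C)C)c(O)c(C(=O)CCC)c2O)=C(O)C(C)(C)C1=O | intermediate
13 | 2-butanoyl-4-{[(3Z)-5-butanoyl-2,6-dihydroxy-3-(3-methylbut-2-en-1-ylidene)-4-oxocyclohexa-1,5-dien-1-yl]methyl}-3,5-dihydroxy-6,6-dimethylcyclohexa-2,4-dien-1-one (ortho-quinone methide, dimethylvinyl arm on the side of the ring carbonyl, not isolated) | CCCC(=O)C1=C(O)C(CC2=C(O)/C(=C/C=C(C)C)C(=O)C(C(=O)CCC)=C2O)=C(O)C(C)(C)C1=O | intermediate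
14 | 2-butanoyl-4-[(8-butanoyl-5,7-dihydroxy-2,2-dimethyl-2H-chromen-6-yl)methyl]-3,5-dihydroxy-6,6-dimethylcyclohexa-2,4-dien-1-one | CCCC(=O)C1=C(O)C(Cc2c(O)c3c(c(C(=O)CCC)c2O)OC(C)(C)C=C3)=C(O)C(C)(C)C1=O | target

## Step count

Total steps: 4. Longest linear sequence: 3 steps (1 → 3 → 6 or 8 → 14).

## Steps most likely to fail, with fallbacks

**Step 4 (highest risk).** Two things can go wrong. The pyran may close through the bridge-side oxygen and give the regioisomeric chromene; simple prenylated acylphenols usually cyclise through the oxygen para to the ketone, so a mixture is possible. DDQ may also attack the bridge CH2. The fallback closes the ring on the monomer with the para oxygen blocked and installs the bridge last. It sets out from 8. Chloromethyl methyl ether (1.0 equiv) and i-Pr2NEt in CH2Cl2 at 0 °C alkylate the most acidic, non-chelated para hydroxyl to give the 4-O-methoxymethyl ether F1. DDQ in benzene (rt to 60 °C) can then close the pyran only through the hydroxyl next to the ketone, giving the methoxymethyl-protected chromene F2. HCl in MeOH at 40 °C removes the acetal to give the chromene monomer F3, 1-(5,7-dihydroxy-2,2-dimethyl-2H-chromen-8-yl)butan-1-one. F3 is heated in MeCN at 60 °C with the Mannich base hydrochloride 10, made from 6 and 9 as in step 4. The methylene trione 11 alkylates the only free ring carbon of F3, and the sequence comes back to the route at 14.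

**Step 3.** Mono-C-prenylation of a phloroglucinol competes with bis-, geminal and O-alkylation, so about 40% is the realistic yield. The fallback sets out from 3 and makes the C–C bond by O-alkylation followed by O-to-C migration. K2CO3 and prenyl bromide 7 in acetone at rt alkylate the most acidic para hydroxyl to give the 4-O-prenyl ether F4. BF3·OEt2 in CH2Cl2 at −40 °C to 0 °C then ionises the ether and returns the prenyl group to the ring ([1,3] shift). Both ortho carbons are equivalent and the para position carries the ketone, so the only C-prenyl product is 8, where the fallback rejoins the route.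

**Step 2.** Over-methylation to the trimethyl compound and under-methylation lower the yield and complicate purification. The fallback sets out from 1 and blocks the carbon that over-methylates. Friedel–Crafts acylation with 2.2 equiv of 2 (AlCl3, PhNO2, 60 °C) gives the diketone F5, 2,4-dibutanoylphloroglucinol, which has one free ring carbon. NaOMe and MeI in MeOH can then only gem-dimethylate that carbon, giving dibutanoylfilicinic acid F6. One of the two equivalent acyl groups is removed by acid retro-Claisen cleavage (80% aq. H2SO4, 60–80 °C, stopped at mono-deacylation), which returns to the route at 6.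

## Further compounds

F1 | step 4 | 1-[2,6-dihydroxy-4-(methoxymethoxy)-3-(3-methylbut-2-en-1-yl)phenyl]butan-1-one | CCCC(=O)c1c(O)cc(OCOC)c(CC=C(C)C)c1O
F2 | step 4 | 1-[7-hydroxy-5-(methoxymethoxy)-2,2-dimethyl-2H-chromen-8-yl]butan-1-one | CCCC(=O)c1c(O)cc(OCOC)c2C=CC(C)(C)Oc12
F3 | step 4 | 1-(5,7-dihydroxy-2,2-dimethyl-2H-chromen-8-yl)butan-1-one | CCCC(=O)c1c(O)cc(O)c2C=CC(C)(C)Oc12
F4 | step 3 | 1-{2,6-dihydroxy-4-[(3-methylbut-2-en-1-yl)oxy]phenyl}butan-1-one | CCCC(=O)c1c(O)cc(OCC=C(C)C)cc1O
F5 | step 2 | 1,1'-(2,4,6-trihydroxy-1,3-phenylene)di(butan-1-one) | CCCC(=O)c1c(O)cc(O)c(C(=O)CCC)c1O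
F6 | step 2 | 2,4-dibutanoyl-3,5-dihydroxy-6,6-dimethylcyclohexa-2,4-dien-1-one | CCCC(=O)C1=C(O)C(C(=O)CCC)=C(O)C(C)(C)C1=O
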